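**Strategy**

Ring C is closed by an oxa-Povarov (4+2) annulation. An aryl oxocarbenium ion spanning C4a=C8a–O1=C2 (ortho carbon of ring A, the ether oxygen and the benzylic carbon that bears ring B) takes up C3 and C4 as (E)-1,2-bis(benzyloxy)ethene, so that C2–C3 and C4–C4a form in one operation and C2 and C3 are set trans. The step exploits the nucleophilic ortho position of the phloroglucinol-type ring A and the acetal oxidation level of C2. Its precursor is an O-aryl O-pivaloyl acetal of a ring B aldehyde that already carries the 3'-O-galloyl ester. The surplus C4 benzyloxy group is removed by ionic hydrogenation before global hydrogenolysis.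

Key step: step 5

Remark: the 3'- and 5'-oxygens of ring B are equivalent by rotation about C2–C1', so only one ester position exists; the sense of induction of the chiral acid in step 5 cannot be predicted, so the first runs settle which enantiomer is used.

**Route**

Step 1
Reactants: 1 3,4,5-trihydroxybenzaldehyde
Product: 2 3,4-bis(benzyloxy)-5-hydroxybenzaldehyde
Conditions: BnBr (2.0 equiv), K2CO3 (2.0 equiv), DMF, 0 °C to rt, argon
Reagents that add atoms: benzyl bromide, BrCc1ccccc1
Why: Williamson etherification in which the most acidic 4-OH (para to the aldehyde) reacts first and the two remaining hydroxyls are equivalent, so the second benzylation can only give the 3,4-pattern, while two equivalents of base and halide limit the third.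

Step 2
Reactants: 2 3,4-bis(benzyloxy)-5-hydroxybenzaldehyde; 3 3,4,5-tris(benzyloxy)benzoic acid
Product: 4 2,3-bis(benzyloxy)-5-formylphenyl 3,4,5-tris(benzyloxy)benzoate
Conditions: DCC (1.2 equiv), DMAP (0.1 equiv), CH2Cl2, 0 °C to rt
Reagents that add atoms: none
Why: Steglich esterification of the single free phenol through the acylpyridinium intermediate, with the aldehyde and benzyl ethers inert.

Step 3
Reactants: 4 2,3-bis(benzyloxy)-5-formylphenyl 3,4,5-tris(benzyloxy)benzoate; 5 3,5-bis(benzyloxy)phenol
Product: 7 [3,5-bis(benzyloxy)phenoxy]{3,4-bis(benzyloxy)-5-[3,4,5-tris(benzyloxy)benzoyloxy]phenyl}methyl pivalate (racemic at the acetal carbon), via α-chlorobenzyl pivalate 6 (not isolated)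
Conditions: pivaloyl chloride (1.05 equiv), ZnCl2 (5 mol%), CH2Cl2, 0 °C to rt; then iPr2NEt (2.5 equiv), 5 (1.0 equiv), CH2Cl2, −20 °C to rt
Reagents that add atoms: pivaloyl chloride, CC(C)(C)C(=O)Cl
Why: ZnCl2-catalysed addition of an acyl chloride to an aldehyde gives the α-chloroalkyl ester, which O-alkylates the phenol as in acyloxyalkyl aryl ether formation; the bulky pivalate suppresses acyl transfer, and the racemic acetal carbon is of no consequence because it becomes planar in step 5.

Step 4
Reactants: 8 (E)-1,2-diiodoethene; 9 benzyl alcohol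
Product: 10 (E)-1,2-bis(benzyloxy)ethene
Conditions: CuI (10 mol%), 3,4,7,8-tetramethyl-1,10-phenanthroline (20 mol%), Cs2CO3 (3 equiv), 9 (4 equiv), toluene, 80 °C
Reagents that add atoms: none
Why: Ullmann-type copper-catalysed C–O coupling of a vinyl iodide with an alcohol, which retains alkene geometry, applied at both termini to give the E enediol diether.

Step 5
Reactants: 7 [3,5-bis(benzyloxy)phenoxy]{3,4-bis(benzyloxy)-5-[3,4,5-tris(benzyloxy)benzoyloxy]phenyl}methyl pivalate; 10 (E)-1,2-bis(benzyloxy)ethene
Product: 12 (2R,3S,4R)-3,4,5,7-tetrakis(benzyloxy)-2-{3,4-bis(benzyloxy)-5-[3,4,5-tris(benzyloxy)benzoyloxy]phenyl}chromane (2,3-trans-3,4-trans), via aryl oxocarbenium ion 11 (not isolated)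
Conditions: 10 (2.5 equiv), 3,3'-bis(2,4,6-triisopropylphenyl)-BINOL N-triflylphosphoramide (10 mol%; its enantiomer chosen for (2R,3S,4R)-12), 4 Å MS, toluene, −60 °C; Et3N quench
Reagents that add atoms: none
Why: Proposed new method: the chiral acid protonates the pivalate of 7, pivalic acid leaves and the (E)-aryl oxocarbenium ion 11 stays paired with the chiral phosphoramidate; its 2-oxonia-diene C4a=C8a–O1(+)=C2 takes up enediol ether 10 in a polar, asynchronous (4+2) cycloaddition in which C2–C3 forms first and the benzyloxy-stabilised cation at C4 is trapped by the ortho carbon C4a of ring A, rearomatisation returning the proton to the catalyst. The closest known reactions are the SnCl4-promoted oxa-Povarov reaction of aryl oxocarbenium ions with alkenes and the chiral-phosphoric-acid-catalysed Povarov reaction of N-aryl imines with (E)-enecarbamates; an enantioselective oxa-Povarov reaction has not been shown. Ring C is closed as a six-membered ring in a (4+2) mode, the second bond by a 6-exo-trig Friedel–Crafts attack on the C4 oxocarbenium carbon. The relative configuration follows from the alkene: the E geometry fixes 3,4-trans, and the usual endo placement of the C4 donor (2,4-cis, all substituents pseudo-equatorial in the half-chair) then gives 2,3-trans, as with (E)-anethole and (E)-enecarbamates in Povarov reactions; the absolute configuration (attack on the Si face of C2) must come from the chiral anion. The step needs ionisation with loss of the carboxylate and not of the aryloxide, which the pivalate leaving group secures, and ortho ring closure without regiochemical choice, which holds because both ortho positions of the 3,5-bis(benzyloxy)phenoxy group are equivalent and the dienophile is symmetrical.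

Step 6
Reactants: 12 (2R,3S,4R)-3,4,5,7-tetrakis(benzyloxy)-2-{3,4-bis(benzyloxy)-5-[3,4,5-tris(benzyloxy)benzoyloxy]phenyl}chromane
Product: 13 (2R,3S)-3,5,7-tris(benzyloxy)-2-{3,4-bis(benzyloxy)-5-[3,4,5-tris(benzyloxy)benzoyloxy]phenyl}chromane
Conditions: Et3SiH (5 equiv), BF3·OEt2 (1.5 equiv), CH2Cl2, −78 to −30 °C
Reagents that add atoms: none
Why: Ionic hydrogenation in which BF3 ionises only the C4 benzyl ether, whose cation is stabilised by the two ortho/para oxygens of ring A, and the silane delivers hydride; C2 and C3 are untouched and the C3 benzyl ether cannot ionise.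

Step 7
Reactants: 13 (2R,3S)-3,5,7-tris(benzyloxy)-2-{3,4-bis(benzyloxy)-5-[3,4,5-tris(benzyloxy)benzoyloxy]phenyl}chromane
Product: 14 gallocatechin 3'-O-gallate, (2R,3S)
Conditions: H2 (1 atm), Pd(OH)2/C (20 wt%), THF/MeOH 1:1, rt
Reagents that add atoms: none
Why: Hydrogenolysis of all eight benzyl ethers under neutral conditions should leave the aryl ester, the C2–O1 bond and both stereocenters intact and avoids base-induced acyl migration to the 4'-hydroxyl.

**Compound list**

1 | 3,4,5-trihydroxybenzaldehyde | O=Cc1cc(O)c(O)c(O)c1 | starting material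
2 | 3,4-bis(benzyloxy)-5-hydroxybenzaldehyde | O=Cc1cc(OCc2ccccc2)c(OCc2ccccc2)c(O)c1 | intermediate
3 | 3,4,5-tris(benzyloxy)benzoic acid | OC(=O)c1cc(OCc2ccccc2)c(OCc2ccccc2)c(OCc2ccccc2)c1 | starting material
4 | 2,3-bis(benzyloxy)-5-formylphenyl 3,4,5-tris(benzyloxy)benzoate | O=Cc1cc(OCc2ccccc2)c(OCc2ccccc2)c(OC(=O)c2cc(OCc3ccccc3)c(OCc3ccccc3)c(OCc3ccccc3)c2)c1 | intermediate
5 | 3,5-bis(benzyloxy)phenol | Oc1cc(OCc2ccccc2)cc(OCc2ccccc2)c1 | starting material
6 | {3,4-bis(benzyloxy)-5-[3,4,5-tris(benzyloxy)benzoyloxy]phenyl}(chloro)methyl pivalate (racemic, not isolated) | CC(C)(C)C(=O)OC(Cl)c1cc(OCc2ccccc2)c(OCc2ccccc2)c(OC(=O)c2cc(OCc3ccccc3)c(OCc3ccccc3)c(OCc3ccccc3)c2)c1 | intermediate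
7 | [3,5-bis(benzyloxy)phenoxy]{3,4-bis(benzyloxy)-5-[3,4,5-tris(benzyloxy)benzoyloxy]phenyl}methyl pivalate (racemic) | CC(C)(C)C(=O)OC(Oc1cc(OCc2ccccc2)cc(OCc2ccccc2)c1)c1cc(OCc2ccccc2)c(OCc2ccccc2)c(OC(=O)c2cc(OCc3ccccc3)c(OCc3ccccc3)c(OCc3ccccc3)c2)c1 | intermediate
8 | (E)-1,2-diiodoethene | I/C=C/I | starting material
9 | benzyl alcohol | OCc1ccccc1 | starting material
10 | (E)-1,2-bis(benzyloxy)ethene | c1ccccc1CO/C=C/OCc1ccccc1 | intermediate
11 | aryl oxocarbenium ion [3,5-bis(benzyloxy)phenyl]{3,4-bis(benzyloxy)-5-[3,4,5-tris(benzyloxy)benzoyloxy]benzylidene}oxonium, ion-paired with the chiral phosphoramidate (not isolated) | c1ccccc1COc1cc(OCc2ccccc2)cc([O+]=Cc2cc(OCc3ccccc3)c(OCc3ccccc3)c(OC(=O)c3cc(OCc4ccccc4)c(OCc4ccccc4)c(OCc4ccccc4)c3)c2)c1 | intermediate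
12 | (2R,3S,4R)-3,4,5,7-tetrakis(benzyloxy)-2-{3,4-bis(benzyloxy)-5-[3,4,5-tris(benzyloxy)benzoyloxy]phenyl}chromane | O=C(Oc1cc([C@H]2Oc3cc(OCc4ccccc4)cc(OCc4ccccc4)c3[C@@H](OCc3ccccc3)[C@@H]2OCc2ccccc2)cc(OCc2ccccc2)c1OCc1ccccc1)c1cc(OCc2ccccc2)c(OCc2ccccc2)c(OCc2ccccc2)c1 | intermediate
13 | (2R,3S)-3,5,7-tris(benzyloxy)-2-{3,4-bis(benzyloxy)-5-[3,4,5-tris(benzyloxy)benzoyloxy]phenyl}chromane | O=C(Oc1cc([C@H]2Oc3cc(OCc4ccccc4)cc(OCc4ccccc4)c3C[C@@H]2OCc2ccccc2)cc(OCc2ccccc2)c1OCc1ccccc1)c1cc(OCc2ccccc2)c(OCc2ccccc2)c(OCc2ccccc2)c1 | intermediate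
14 | gallocatechin 3'-O-gallate, (2R,3S) | O=C(Oc1cc([C@H]2Oc3cc(O)cc(O)c3C[C@@H]2O)cc(O)c1O)c1cc(O)c(O)c(O)c1 | target

**Step count**

Total step count: 7. Longest linear sequence: 6 (steps 1, 2, 3, 5, 6, 7).

**Steps most likely to fail**

1. Step 5 (key step, proposed new method). The ion pair may discriminate the two faces of C2 poorly, and the endo preference may erode and open the 2,3-cis series. The C4 benzyl ether of the product may also ionise again and lead to elimination or oligomerisation, the cation may alkylate ring A of a second molecule, and the acid may consume the enol ether. The fallback sets out from 7 (with 10) and comes back at 12. SnCl4 (1.1 equiv) in CH2Cl2 at −78 °C, the established achiral conditions for oxa-Povarov annulation, should give racemic material, that is 12 together with the (2S,3R,4S) enantiomer of 12 F1. Preparative chromatography on a chiral stationary phase (supercritical CO2, amylose tris(3,5-dimethylphenylcarbamate)) then delivers 12. Asymmetric induction is thereby replaced by resolution of a racemate.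

2. Step 3. Addition of pivaloyl chloride to the electron-rich aldehyde may stay incomplete or revert. The very electron-rich phenol may be alkylated on carbon instead of oxygen, acyl transfer may give the aryl pivalate, and the labile acetal may hydrolyse during isolation. The fallback sets out from 4 and comes back at 12. HC(OMe)3 with catalytic PPTS in CH2Cl2/MeOH gives the dimethyl acetal F2. Acetyl chloride converts it into the α-chloro methyl ether F3, which is used crude. Reaction with 5 and iPr2NEt gives the O-methyl O-aryl acetal F4. F4 then takes the place of 7 in step 5, ionised by the chiral acid or, if the methoxy group does not leave selectively, by SnCl4 at −78 °C followed by the resolution described above.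

3. Step 4. The second C–O coupling on the now electron-rich vinyl iodide may stall, dehydrohalogenation may compete, and partial E/Z isomerisation would feed the 2,3-cis series into step 5. The fallback sets out from 9 and comes back at 10. It is a Chan–Lam-type oxidative coupling of 9 with commercial (E)-1,2-bis(4,4,5,5-tetramethyl-1,3,2-dioxaborolan-2-yl)ethene, using Cu(OAc)2, Et3N and 4 Å MS in CH2Cl2 at rt under air. The C–O bond is formed with retention from a vinyl boronate instead of a vinyl iodide, and no new compound is made (F0).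

**Further compounds**

F1 | step 5 | (2S,3R,4S)-3,4,5,7-tetrakis(benzyloxy)-2-{3,4-bis(benzyloxy)-5-[3,4,5-tris(benzyloxy)benzoyloxy]phenyl}chromane (enantiomer of 12) | O=C(Oc1cc([C@@H]2Oc3cc(OCc4ccccc4)cc(OCc4ccccc4)c3[C@H](OCc3ccccc3)[C@H]2OCc2ccccc2)cc(OCc2ccccc2)c1OCc1ccccc1)c1cc(OCc2ccccc2)c(OCc2ccccc2)c(OCc2ccccc2)c1
F2 | step 3 | 2,3-bis(benzyloxy)-5-(dimethoxymethyl)phenyl 3,4,5-tris(benzyloxy)benzoate | COC(OC)c1cc(OCc2ccccc2)c(OCc2ccccc2)c(OC(=O)c2cc(OCc3ccccc3)c(OCc3ccccc3)c(OCc3ccccc3)c2)c1
F3 | step 3 | 2,3-bis(benzyloxy)-5-[chloro(methoxy)methyl]phenyl 3,4,5-tris(benzyloxy)benzoate (racemic) | COC(Cl)c1cc(OCc2ccccc2)c(OCc2ccccc2)c(OC(=O)c2cc(OCc3ccccc3)c(OCc3ccccc3)c(OCc3ccccc3)c2)c1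
F4 | step 3 | 2,3-bis(benzyloxy)-5-{[3,5-bis(benzyloxy)phenoxy](methoxy)methyl}phenyl 3,4,5-tris(benzyloxy)benzoate (racemic) | COC(Oc1cc(OCc2ccccc2)cc(OCc2ccccc2)c1)c1cc(OCc2ccccc2)c(OCc2ccccc2)c(OC(=O)c2cc(OCc3ccccc3)c(OCc3ccccc3)c(OCc3ccccc3)c2)c1
F0 | step 4 | none | none
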